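**Retrosynthetic overview**
Numbering: ring A is C1 (bears hydroxymethyl carbon C7), C2 (H), C3 and C4 (OH), C5 (Br), C6 (bears bridge carbon C8). Ring B is the 3-bromo-4,5-dihydroxyphenyl group on C8.
Feature used: C7 and C8 are ortho neighbours on ring A, so the C7 oxygen can be tied to C8 as a 1-aryl-1,3-dihydro-2-benzofuran. The C4 hydroxyl lies para to C1 and can be read as a former furan oxygen.
Late disconnections: the O-methyl groups (BBr3, then hydrolysis of the C7 bromide that BBr3 makes), the C8–O bond (ionic hydrogenation), and C5–Br (ortho-bromination of the C4 phenol).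
Key disconnection: C1–C6 and C4–C5, by an intramolecular furan–alkyne Diels–Alder reaction with oxa-bridge opening. The five-membered ether ring and ring A form together, and ring B is bought in.
The precursor ether is split at C7–O into (4-methoxyfuran-2-yl)methanol (two steps from methyl 4-bromofuran-2-carboxylate) and the ethynyl adduct of 3-bromo-4,5-dimethoxybenzaldehyde.

Key step: step 5

Remark: all intermediates with a stereocentre at C8 are made and used as racemates, because C8 ends as a CH2 group.

**Step 1**
Reactants: 1 methyl 4-bromofuran-2-carboxylate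
Product: 2 methyl 4-methoxyfuran-2-carboxylate
Conditions: NaOMe (3 equiv), CuBr (10 mol %), MeOH–NMP, 100 °C, Ar
Reagents that add atoms: sodium methoxide, [Na+].[O-]C
Why: Ullmann-type copper-catalysed methoxylation of a heteroaryl bromide, the standard way from 3-halofurans and 3-halothiophenes to their methyl ethers, should work here because the ring bromide is the only site consumed (methoxide exchange at the methyl ester is degenerate) and the ester tempers the acid sensitivity of the new alkoxyfuran.

**Step 2**
Reactants: 2 methyl 4-methoxyfuran-2-carboxylate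
Product: 3 (4-methoxyfuran-2-yl)methanol
Conditions: LiAlH4 (0.75 equiv), Et2O, 0 °C; then H2O, aq NaOH
Reagents that add atoms: none
Why: LiAlH4 reduction of an ester to the primary alcohol leaves the furan and its methyl ether untouched, and the basic work-up avoids the acid-induced ionisation to which furfuryl alcohols are prone.

**Step 3**
Reactants: 4 3-bromo-4,5-dimethoxybenzaldehyde; 5 ethynylmagnesium bromide
Product: 6 1-(3-bromo-4,5-dimethoxyphenyl)prop-2-yn-1-ol (racemic)
Conditions: 5 (0.5 M in THF, 1.3 equiv), THF, 0 °C; sat. aq NH4Cl
Reagents that add atoms: ethynylmagnesium bromide (5), C#C[Mg]Br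
Why: Grignard 1,2-addition of an alkynyl nucleophile to an aromatic aldehyde is fast at 0 °C and does not touch the aryl bromide; the new C8 stereocentre forms without control as a racemate, which is harmless because C8 ends as CH2.

**Step 4**
Reactants: 3 (4-methoxyfuran-2-yl)methanol; 6 1-(3-bromo-4,5-dimethoxyphenyl)prop-2-yn-1-ol (racemic)
Product: 8 2-({[1-(3-bromo-4,5-dimethoxyphenyl)prop-2-yn-1-yl]oxy}methyl)-4-methoxyfuran (racemic), via furfuryl mesylate 7 (not isolated)
Conditions: (a) 3 (1.1 equiv), MsCl, Et3N, THF, −40 °C, cold filtration; (b) 6, NaH (1.05 equiv), THF–DMF, 0 °C, then solution (a), −40 → 0 °C; chromatography on Et3N-deactivated silica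
Reagents that add atoms: none
Why: Williamson ether synthesis (SN2 at the primary furfuryl carbon C7 by the sodium alkoxide of 6, a kind of alkoxide that is routinely O-alkylated) is chosen because joining the two alcohols under acid would invite C-alkylation of the nucleophilic furan C5; the mesylate is made under basic conditions, kept cold and used in slight excess so that no alkoxide is left to isomerise the alkyne to an allene, and C8 is not touched.

**Step 5**
Reactants: 8 2-({[1-(3-bromo-4,5-dimethoxyphenyl)prop-2-yn-1-yl]oxy}methyl)-4-methoxyfuran (racemic)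
Product: 10 1-(3-bromo-4,5-dimethoxyphenyl)-5-methoxy-1,3-dihydro-2-benzofuran-6-ol (racemic), via oxanorbornadiene cycloadduct 9 (not isolated)
Conditions: 1,2-dichlorobenzene (0.02 M), BHT (5 mol %), 190–200 °C (sealed vessel, microwave), Ar; cool to rt, then anhydrous CSA (10 mol %)
Reagents that add atoms: none
Why: On heating, the furan (diene, furan C2 to C5) and the tethered alkyne join in a concerted suprafacial [4+2] cycloaddition, furan C2 bonding to the internal alkyne carbon (C1–C6) and furan C5 to the terminal one (C4–C5) to give 9, after which acid protonates the bridge oxygen, the C1–O bond breaks and loss of the C4 proton gives the phenol. The closest known reactions are the thermal intramolecular Diels–Alder reactions of donor-substituted furans with tethered alkynes that carry no acceptor, which run at 180–220 °C and end in phenols, and the acid opening of 7-oxanorbornadienes; 3-alkoxyfurans are known to be unusually reactive dienes that cycloadd irreversibly. The five-membered ether ring closes through C1–C6, the three-atom tether C7–O–C8 folding the internal alkyne carbon onto furan C2 in an exo-dig sense, and the six-membered carbocycle closes in the same pericyclic event through C1–C6 and C4–C5. The bridgeheads C1 and C4 of 9 are set as a pair by the geometry of the bicycle and without control relative to C8, but both become sp2 on aromatisation, so no new stereocentre survives and C8 stays racemic. Two selectivities are needed: the orientation of the cycloaddition, which the short tether enforces, and cleavage of C1–O rather than C4–O, which is secured because a cation at C1 is tertiary, allylic to C5=C6 and conjugated through C2=C3 with the C3 methoxy group, whereas at C4 the methoxy group would sit on the central carbon of the allyl system and give no help. High dilution, exclusion of air and BHT suppress intermolecular and radical decay at the temperature that the unactivated alkyne demands, and aromatisation withdraws 9 from the retro-Diels–Alder equilibrium.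

**Step 6**
Reactants: 10 1-(3-bromo-4,5-dimethoxyphenyl)-5-methoxy-1,3-dihydro-2-benzofuran-6-ol (racemic)
Product: 11 7-bromo-1-(3-bromo-4,5-dimethoxyphenyl)-5-methoxy-1,3-dihydro-2-benzofuran-6-ol (racemic)
Conditions: NBS (1.0 equiv), iPr2NH (10 mol %), CH2Cl2, −40 → 0 °C, dark
Reagents that add atoms: N-bromosuccinimide, O=C1CCC(=O)N1Br
Why: Electrophilic aromatic substitution (amine-catalysed ortho-bromination of a phenol with NBS) should go to C5, because the C4 hydroxyl is the strongest director, its para position C1 and its other ortho position C3 are occupied, and both C2 (ortho only to a methyl ether) and the non-phenolic, already brominated ring B are much less reactive; cold, dark conditions spare the C8–H bond.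

**Step 7**
Reactants: 11 7-bromo-1-(3-bromo-4,5-dimethoxyphenyl)-5-methoxy-1,3-dihydro-2-benzofuran-6-ol (racemic)
Product: 12 2-bromo-3-[(3-bromo-4,5-dimethoxyphenyl)methyl]-4-(hydroxymethyl)-6-methoxyphenol
Conditions: Et3SiH (1.3 equiv), TFA (5 equiv), CH2Cl2, −20 → 0 °C; pH 7 buffer
Reagents that add atoms: none
Why: Ionic hydrogenation: TFA ionises the C8–O bond, because the resulting diarylmethyl cation is stabilised by ring B and by the C3 methoxy group para to C6, and Et3SiH delivers hydride to C8, which frees the C7 oxygen as the hydroxymethyl group and removes the stereocentre, while low temperature and near-stoichiometric silane keep the far less easily ionised primary C7–OH from reacting further.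

**Step 8**
Reactants: 12 2-bromo-3-[(3-bromo-4,5-dimethoxyphenyl)methyl]-4-(hydroxymethyl)-6-methoxyphenol
Product: 14 5-hydroxyisoavrainvilleol, 3-bromo-4-[(3-bromo-4,5-dihydroxyphenyl)methyl]-5-(hydroxymethyl)benzene-1,2-diol, via tetrahydroxy benzylic bromide 13 (not isolated)
Conditions: BBr3 (8 equiv), CH2Cl2, −78 → 0 °C; ice; then acetone–H2O 1:1 (0.01 M), rt; no alcohol solvents in work-up or purification
Reagents that add atoms: water, O
Why: Lewis-acid cleavage of aryl methyl ethers with BBr3 removes the three methyl groups as bromomethane but also turns the electron-rich benzylic alcohol into bromide 13, which is accepted and corrected in the same operation, since a 4-hydroxybenzylic bromide solvolyses readily in dilute aqueous acetone by way of the para-quinone methide and so returns the CH2OH group.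

**Compound list**
1 | methyl 4-bromofuran-2-carboxylate | COC(=O)c1cc(Br)co1 | starting material
2 | methyl 4-methoxyfuran-2-carboxylate | COC(=O)c1cc(OC)co1 | intermediate
3 | (4-methoxyfuran-2-yl)methanol | OCc1cc(OC)co1 | intermediate
4 | 3-bromo-4,5-dimethoxybenzaldehyde | COc1cc(C=O)cc(Br)c1OC | starting material
5 | ethynylmagnesium bromide | C#C[Mg]Br | starting material
6 | 1-(3-bromo-4,5-dimethoxyphenyl)prop-2-yn-1-ol (racemic) | C#CC(O)c1cc(OC)c(OC)c(Br)c1 | intermediate
7 | (4-methoxyfuran-2-yl)methyl methanesulfonate (not isolated) | COc1coc(COS(C)(=O)=O)c1 | intermediate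
8 | 2-({[1-(3-bromo-4,5-dimethoxyphenyl)prop-2-yn-1-yl]oxy}methyl)-4-methoxyfuran (racemic) | COc1coc(COC(C#C)c2cc(OC)c(OC)c(Br)c2)c1 | intermediate
9 | 4-(3-bromo-4,5-dimethoxyphenyl)-8-methoxy-3,10-dioxatricyclo[5.2.1.0^1,5]deca-5,8-diene (racemic, mixture of epimers at the aryl-bearing carbon; not isolated) | COC1=CC23COC(c4cc(OC)c(OC)c(Br)c4)C2=CC1O3 | intermediate
10 | 1-(3-bromo-4,5-dimethoxyphenyl)-5-methoxy-1,3-dihydro-2-benzofuran-6-ol (racemic) | COc1cc2c(cc1O)C(c1cc(OC)c(OC)c(Br)c1)OC2 | intermediate
11 | 7-bromo-1-(3-bromo-4,5-dimethoxyphenyl)-5-methoxy-1,3-dihydro-2-benzofuran-6-ol (racemic) | COc1cc2c(c(Br)c1O)C(c1cc(OC)c(OC)c(Br)c1)OC2 | intermediate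
12 | 2-bromo-3-[(3-bromo-4,5-dimethoxyphenyl)methyl]-4-(hydroxymethyl)-6-methoxyphenol | COc1cc(CO)c(Cc2cc(OC)c(OC)c(Br)c2)c(Br)c1O | intermediate
13 | 3-bromo-4-[(3-bromo-4,5-dihydroxyphenyl)methyl]-5-(bromomethyl)benzene-1,2-diol (not isolated) | BrCc1cc(O)c(O)c(Br)c1Cc1cc(O)c(O)c(Br)c1 | intermediate
14 | 5-hydroxyisoavrainvilleol, 3-bromo-4-[(3-bromo-4,5-dihydroxyphenyl)methyl]-5-(hydroxymethyl)benzene-1,2-diol | OCc1cc(O)c(O)c(Br)c1Cc1cc(O)c(O)c(Br)c1 | target

Total step count: 8
Longest linear sequence: 7 steps (steps 1, 2, 4, 5, 6, 7, 8)

**Steps most likely to fail**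

**Step 5.**
- Risk: ring closure may lag behind thermal breakdown of the doubly activated ether, because a terminal alkyne without an acceptor is a slow dienophile.
- Approach: the fallback sets out from 8 and activates the dienophile instead of forcing the temperature.
- LDA (THF, −78 °C) followed by methyl chloroformate should give methyl 4-(3-bromo-4,5-dimethoxyphenyl)-4-[(4-methoxyfuran-2-yl)methoxy]but-2-ynoate F1. Its acceptor-substituted alkyne belongs to the class that adds to tethered furans in toluene at 80–110 °C.
- Heating should give methyl 4-(3-bromo-4,5-dimethoxyphenyl)-8-methoxy-3,10-dioxatricyclo[5.2.1.0^1,5]deca-5,8-diene-6-carboxylate F2. CSA should open this to methyl 3-(3-bromo-4,5-dimethoxyphenyl)-5-hydroxy-6-methoxy-1,3-dihydro-2-benzofuran-4-carboxylate F3.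
- Saponification (KOH, aqueous dioxane, 80 °C) should give 3-(3-bromo-4,5-dimethoxyphenyl)-5-hydroxy-6-methoxy-1,3-dihydro-2-benzofuran-4-carboxylic acid F4.
- Ipso-bromodecarboxylation of this ortho-hydroxybenzoic acid with NBS (MeCN, rt) places bromine on C5 as CO2 leaves.
- The sequence comes back to the route at 11, so step 6 is no longer needed.

**Step 4.**
- Risk: the furfuryl mesylate may ionise and self-alkylate before it meets the alkoxide, or the base may isomerise the product alkyne to an allene.
- Approach: the fallback sets out from 6 (with 3 as partner) and reverses the polarity, so that the C8–O bond is formed instead of C7–O.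
- MsCl and Et3N (CH2Cl2, −30 °C) should convert 6 into 1-(3-bromo-4,5-dimethoxyphenyl)prop-2-yn-1-yl methanesulfonate F5, a much less fragile electrophile.
- The sodium alkoxide of 3 (NaH, THF, −20 → 0 °C) displaces it in an SN2 reaction.
- The sequence comes back to the route at 8.

**Step 8.**
- Risk: while C7 carries a leaving group in the presence of a Lewis acid, Friedel–Crafts closure onto ring B (a six-membered ring) or intermolecular alkylation may compete with clean demethylation and hydrolysis.
- Approach: the fallback sets out from 11 and changes the order of events, so that the hydroxymethyl group never meets BBr3.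
- BBr3 (CH2Cl2, −78 → 0 °C) and aqueous work-up on 11 should give 7-bromo-1-(3-bromo-4,5-dihydroxyphenyl)-1,3-dihydro-2-benzofuran-5,6-diol F6. If the Lewis acid opens a benzylic C–O bond, it should re-close on hydrolysis by way of the quinone methide.
- Ionic hydrogenation with Et3SiH and TFA (CH2Cl2–MeCN, −20 °C), as in step 7, then opens C8–O as the last operation.
- The sequence comes back to the route at 14.

**Further compounds**
F1 | step 5 | methyl 4-(3-bromo-4,5-dimethoxyphenyl)-4-[(4-methoxyfuran-2-yl)methoxy]but-2-ynoate (racemic) | COC(=O)C#CC(OCc1cc(OC)co1)c1cc(OC)c(OC)c(Br)c1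
F2 | step 5 | methyl 4-(3-bromo-4,5-dimethoxyphenyl)-8-methoxy-3,10-dioxatricyclo[5.2.1.0^1,5]deca-5,8-diene-6-carboxylate (racemic, mixture of epimers at the aryl-bearing carbon) | COC1=CC23COC(c4cc(OC)c(OC)c(Br)c4)C2=C(C(=O)OC)C1O3
F3 | step 5 | methyl 3-(3-bromo-4,5-dimethoxyphenyl)-5-hydroxy-6-methoxy-1,3-dihydro-2-benzofuran-4-carboxylate (racemic) | COC(=O)c1c(O)c(OC)cc2c1C(c1cc(OC)c(OC)c(Br)c1)OC2
F4 | step 5 | 3-(3-bromo-4,5-dimethoxyphenyl)-5-hydroxy-6-methoxy-1,3-dihydro-2-benzofuran-4-carboxylic acid (racemic) | OC(=O)c1c(O)c(OC)cc2c1C(c1cc(OC)c(OC)c(Br)c1)OC2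
F5 | step 4 | 1-(3-bromo-4,5-dimethoxyphenyl)prop-2-yn-1-yl methanesulfonate (racemic) | C#CC(OS(C)(=O)=O)c1cc(OC)c(OC)c(Br)c1
F6 | step 8 | 7-bromo-1-(3-bromo-4,5-dihydroxyphenyl)-1,3-dihydro-2-benzofuran-5,6-diol (racemic) | Oc1cc2c(c(Br)c1O)C(c1cc(O)c(O)c(Br)c1)OC2
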